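**Strategy.** The saturated ring is closed by attaching a preassembled C4–C3–C2–C1 chain to the 4-hydroxy-3,5-dimethoxyphenyl ring A at C4a and C8a in one flask. The chain is first hung on the ring A phenol oxygen (O7) as a 2-substituted allyl aryl ether, a bond the target lacks; the precursor is an acyclic diol carrying that ether. Heating moves C4 from O7 to C4a, the only free terminus because both ortho carbons (C6, C8) carry methoxy groups; ionisation of the benzylic alcohol then lets C1 alkylate C8a. Ring A is symmetric about the O7–C4a axis, so C5 and C8a are equivalent and no regiochemical choice arises. The C2 stereocentre, from an Evans aldol, controls C1; C3 follows by hydroboration.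

Key step: step 6

Remark: tetralin locants are used in the text (C1 = CH bearing the pendant aryl group, C4 = benzylic CH2, C4a and C8a = ring-fusion carbons, O7 = phenol oxygen of ring A); the heating and the ionisation in step 6 are run in one flask with a solvent change and are counted as one operation.

**Step 1**
Reactants: 1 2,6-dimethoxyphenol; 2 2,3-dibromoprop-1-ene
Product: 3 2-[(2-bromoprop-2-en-1-yl)oxy]-1,3-dimethoxybenzene
Conditions: K2CO3, acetone, 56 °C
Reagents that add atoms: none
Why: Williamson ether synthesis in which the phenoxide displaces the allylic bromide by SN2 while the vinylic bromide is inert.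

**Step 2**
Reactants: 4 (R)-4-benzyl-1,3-oxazolidin-2-one; 5 bromoacetyl bromide
Product: 7 (R)-4-benzyl-3-(2-bromoacetyl)-1,3-oxazolidin-2-one, via lithium oxazolidinide 6 (not isolated)
Conditions: n-BuLi, THF, −78 °C; then 5, −78 °C to 0 °C
Reagents that add atoms: none
Why: N-acylation of the lithiated oxazolidinone, the acyl bromide reacting far faster than the primary alkyl bromide at low temperature.

**Step 3**
Reactants: 7 (R)-4-benzyl-3-(2-bromoacetyl)-1,3-oxazolidin-2-one; 3 2-[(2-bromoprop-2-en-1-yl)oxy]-1,3-dimethoxybenzene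
Product: 9 (4R)-4-benzyl-3-{3-[(2,6-dimethoxyphenoxy)methyl]but-3-enoyl}-1,3-oxazolidin-2-one, via zinc enolate 8 (not isolated)
Conditions: Zn dust (TMSCl-activated), THF, 25 °C; then 3, Pd2(dba)3 (cat.), XPhos, THF, 40 °C
Reagents that add atoms: none
Why: Reformatsky reagent formation followed by Negishi-type α-alkenylation of the zinc enolate (oxidative addition of the vinyl bromide to zerovalent palladium, transmetalation, reductive elimination); the neutral conditions should tolerate the imide and keep the new alkene out of conjugation.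

**Step 4**
Reactants: 9 (4R)-4-benzyl-3-{3-[(2,6-dimethoxyphenoxy)methyl]but-3-enoyl}-1,3-oxazolidin-2-one; 10 4-(benzyloxy)-3-methoxybenzaldehyde
Product: 13 (4R)-4-benzyl-3-{(2R,3R)-3-[4-(benzyloxy)-3-methoxyphenyl]-2-[3-(2,6-dimethoxyphenoxy)prop-1-en-2-yl]-3-hydroxypropanoyl}-1,3-oxazolidin-2-one, via boron enolate 11 (not isolated), via boron aldolate 12 (not isolated)
Conditions: Bu2BOTf, Et3N, CH2Cl2, −78 °C to 0 °C; then 10, −78 °C to 0 °C; pH 7 buffer, MeOH, H2O2, 0 °C
Reagents that add atoms: none
Why: Evans syn-aldol reaction in which the (Z)-boron dienolate adds through its α-carbon in a chair Zimmerman–Traxler transition state on the face opposite the benzyl group of the (R)-auxiliary, setting the (2R) centre (the future C2) and the syn (3R) carbinol.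

**Step 5**
Reactants: 13 the aldol adduct
Product: 14 (1R,2S)-1-[4-(benzyloxy)-3-methoxyphenyl]-2-[3-(2,6-dimethoxyphenoxy)prop-1-en-2-yl]propane-1,3-diol
Conditions: LiBH4, MeOH (1 equiv), THF, 0 °C
Reagents that add atoms: none
Why: Reductive cleavage of the N-acyl oxazolidinone by borohydride gives the primary alcohol and releases the auxiliary without touching either stereocentre or the allyl aryl ether.

**Step 6**
Reactants: 14 (1R,2S)-1-[4-(benzyloxy)-3-methoxyphenyl]-2-[3-(2,6-dimethoxyphenoxy)prop-1-en-2-yl]propane-1,3-diol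
Product: 16 (7S,8R)-8-[4-(benzyloxy)-3-methoxyphenyl]-7-(hydroxymethyl)-1,3-dimethoxy-6-methylidene-5,6,7,8-tetrahydronaphthalen-2-ol, via para-allylphenol 15 (not isolated)
Conditions: PhMe, 190 °C, sealed vessel; then solvent exchange in the same flask, (CF3)2CHOH, 40 °C
Reagents that add atoms: none
Why: Heating induces two consecutive [3,3] shifts (aromatic Claisen rearrangement to a methoxy-blocked ortho carbon, then Cope rearrangement to the para carbon and tautomerisation), the para-Claisen rearrangement known for 2,6-disubstituted aryl allyl ethers, which forms C4–C4a and frees the O7 phenol in 15. In hexafluoropropan-2-ol the 4-alkoxybenzylic alcohol of 15 ionises and the C1 cation is trapped by the neighbouring ring A carbon in an intramolecular Friedel–Crafts alkylation, the closure by which aryltetralin lignans are classically made, forming C8a–C1. This closure is 6-exo-trig at the cationic carbon (ring C8a–C4a–C4–C3–C2–C1), whereas the first bond is made by sigmatropic transfer and closes no ring. The new stereocentre C1 is set by C2 through a chair-like transition state in which the aryl group and the C2 hydroxymethyl group avoid each other, which should give the 1,2-trans (1R) isomer. The step needs para selectivity in the rearrangement, secured by the two methoxy-blocked ortho positions; it needs no choice between the two ring carbons next to C4a, because C5 and C8a are equivalent; and it needs the cation to form only after the phenol is in place, secured by neutral heating before the ionising solvent is added. The weakly acidic solvent should leave the exocyclic alkene and the C2 configuration untouched.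

**Step 7**
Reactants: 16 the 6-methylidene tetralin
Product: 18 (6S,7S,8R)-8-[4-(benzyloxy)-3-methoxyphenyl]-6,7-bis(hydroxymethyl)-1,3-dimethoxy-5,6,7,8-tetrahydronaphthalen-2-ol, via alkylborane 17 (not isolated)
Conditions: 9-BBN (excess), THF, 0 °C to 25 °C; then NaOH (aq), H2O2, 0 °C
Reagents that add atoms: hydrogen peroxide (OO)
Why: Hydroboration–oxidation in which boron adds to the exocyclic CH2 (anti-Markovnikov) and hydrogen is delivered to C3 on the face opposite the C1 aryl group, which the peri methoxy group holds pseudoaxial so that it shields its own face, so the new hydroxymethyl group should end trans to that at C2 (3S).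

**Step 8**
Reactants: 18 the O-benzyl tetralin triol
Product: 19 (6S,7S,8R)-8-(4-hydroxy-3-methoxyphenyl)-6,7-bis(hydroxymethyl)-1,3-dimethoxy-5,6,7,8-tetrahydronaphthalen-2-ol (the target)
Conditions: H2 (1 atm), Pd/C, EtOAc–MeOH, 25 °C
Reagents that add atoms: none
Why: Catalytic hydrogenolysis of the benzyl aryl ether, which should leave the aryl methyl ethers, the alcohols and the diarylmethine C–H untouched.

**Compound list**

1 | 2,6-dimethoxyphenol | COc1cccc(OC)c1O | starting material
2 | 2,3-dibromoprop-1-ene | BrCC(Br)=C | starting material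
3 | 2-[(2-bromoprop-2-en-1-yl)oxy]-1,3-dimethoxybenzene | COc1cccc(OC)c1OCC(Br)=C | intermediate
4 | (R)-4-benzyl-1,3-oxazolidin-2-one | O=C1OC[C@@H](Cc2ccccc2)N1 | starting material
5 | bromoacetyl bromide | BrCC(Br)=O | starting material
6 | lithium (4R)-4-benzyl-2-oxo-1,3-oxazolidin-3-ide | O=C1OC[C@@H](Cc2ccccc2)N1[Li] | intermediate
7 | (R)-4-benzyl-3-(2-bromoacetyl)-1,3-oxazolidin-2-one | O=C1OC[C@@H](Cc2ccccc2)N1C(=O)CBr | intermediate
8 | bromo{2-[(4R)-4-benzyl-2-oxo-1,3-oxazolidin-3-yl]-2-oxoethyl}zinc (Reformatsky reagent of 7) | O=C1OC[C@@H](Cc2ccccc2)N1C(=O)C[Zn]Br | intermediate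
9 | (4R)-4-benzyl-3-{3-[(2,6-dimethoxyphenoxy)methyl]but-3-enoyl}-1,3-oxazolidin-2-one | O=C1OC[C@@H](Cc2ccccc2)N1C(=O)CC(=C)COc1c(OC)cccc1OC | intermediate
10 | 4-(benzyloxy)-3-methoxybenzaldehyde | COc1cc(C=O)ccc1OCc1ccccc1 | starting material
11 | (Z)-O-dibutylboryl dienolate of 9 | O=C1OC[C@@H](Cc2ccccc2)N1/C(OB(CCCC)CCCC)=C/C(=C)COc1c(OC)cccc1OC | intermediate
12 | O-dibutylboryl aldolate of 13 (boron on the carbinol oxygen) | O=C1OC[C@@H](Cc2ccccc2)N1C(=O)[C@@H]([C@@H](OB(CCCC)CCCC)c1ccc(OCc2ccccc2)c(OC)c1)C(=C)COc1c(OC)cccc1OC | intermediate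
13 | (4R)-4-benzyl-3-{(2R,3R)-3-[4-(benzyloxy)-3-methoxyphenyl]-2-[3-(2,6-dimethoxyphenoxy)prop-1-en-2-yl]-3-hydroxypropanoyl}-1,3-oxazolidin-2-one | O=C1OC[C@@H](Cc2ccccc2)N1C(=O)[C@@H]([C@@H](O)c1ccc(OCc2ccccc2)c(OC)c1)C(=C)COc1c(OC)cccc1OC | intermediate
14 | (1R,2S)-1-[4-(benzyloxy)-3-methoxyphenyl]-2-[3-(2,6-dimethoxyphenoxy)prop-1-en-2-yl]propane-1,3-diol | C=C(COc1c(OC)cccc1OC)[C@@H](CO)[C@@H](O)c1ccc(OCc2ccccc2)c(OC)c1 | intermediate
15 | (1R,2S)-1-[4-(benzyloxy)-3-methoxyphenyl]-2-[3-(4-hydroxy-3,5-dimethoxyphenyl)prop-1-en-2-yl]propane-1,3-diol | C=C(Cc1cc(OC)c(O)c(OC)c1)[C@@H](CO)[C@@H](O)c1ccc(OCc2ccccc2)c(OC)c1 | intermediate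
16 | (7S,8R)-8-[4-(benzyloxy)-3-methoxyphenyl]-7-(hydroxymethyl)-1,3-dimethoxy-6-methylidene-5,6,7,8-tetrahydronaphthalen-2-ol | COc1cc([C@@H]2c3c(cc(OC)c(O)c3OC)CC(=C)[C@H]2CO)ccc1OCc1ccccc1 | intermediate
17 | B-alkyl-9-BBN adduct of 16: compound 18 with the C6 CH2OH replaced by CH2–(9-borabicyclo[3.3.1]nonan-9-yl), hydroxyl groups drawn free | COc1cc([C@@H]2c3c(cc(OC)c(O)c3OC)C[C@H](CB4C5CCCC4CCC5)[C@H]2CO)ccc1OCc1ccccc1 | intermediate
18 | (6S,7S,8R)-8-[4-(benzyloxy)-3-methoxyphenyl]-6,7-bis(hydroxymethyl)-1,3-dimethoxy-5,6,7,8-tetrahydronaphthalen-2-ol | COc1cc([C@@H]2c3c(cc(OC)c(O)c3OC)C[C@H](CO)[C@H]2CO)ccc1OCc1ccccc1 | intermediate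
19 | (6S,7S,8R)-8-(4-hydroxy-3-methoxyphenyl)-6,7-bis(hydroxymethyl)-1,3-dimethoxy-5,6,7,8-tetrahydronaphthalen-2-ol | COc1cc([C@@H]2c3c(cc(OC)c(O)c3OC)C[C@H](CO)[C@H]2CO)ccc1O | target

**Step count.** Total: 8 steps. Longest linear sequence: 7 steps (1, 3, 4, 5, 6, 7, 8; step 2 prepares the second partner of step 3).

**Steps most likely to fail**

Step 6. The benzylic hydroxyl may be lost during the heating period by thermal dehydration or premature ionisation, which would lead to intermolecular alkylation or to erosion of the C2 configuration through a reversible styrene. The fallback is stepwise and keeps the cation precursor masked. It sets out from 14, which is converted with 2,2-dimethoxypropane and pyridinium p-toluenesulfonate into the acetonide F1. The para-Claisen rearrangement is run on F1 (PhMe, 190 °C) and the phenol acetonide F2 is isolated. F2 is then treated with catalytic Sc(OTf)3 in CH2Cl2, which opens the benzylic C–O bond of the dioxane, closes the ring at C8a and releases acetone. The fallback comes back to the route at 16.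

Step 7. Facial selectivity of hydrogen delivery to C3 may be poor or reversed; attack on the face of the aryl group would give the 2,3-cis isomer. The fallback puts oxygen on first and brings hydrogen in by a 1,2-shift. It sets out from 16, which is epoxidised (mCPBA, NaHCO3, CH2Cl2, 0 °C) to the spiro-epoxide F3. MgBr2·OEt2 then triggers a Meinwald rearrangement in which hydride migrates to C3 anti to the departing oxygen. The formyl group of the aldehyde F4 therefore ends on the face that the oxidant attacked, the opposite outcome to hydroboration for the same facial preference. NaBH4 is added directly and reduces F4, and the fallback comes back to the route at 18.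

Step 3. The alkenylpalladium intermediate may undergo β-elimination of the aryloxide, or transmetalation of the imide zinc enolate may be sluggish. The fallback makes the C2–carbonyl bond instead of the C2–C3 bond. It sets out from 1, which is alkylated with 3-chloro-2-(chloromethyl)prop-1-ene (K2CO3, acetone) to the allylic chloride F5. Mg in THF followed by CO2 gives the but-3-enoic acid F6; the two allyl termini are equivalent, so carboxylation can give only one skeleton. F6 is coupled to 4 through the pivalic mixed anhydride (t-BuCOCl, Et3N; then 4, LiCl), and the fallback comes back to the route at 9.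

**Further compounds**

F1 | step 6 | (4R,5S)-4-[4-(benzyloxy)-3-methoxyphenyl]-5-[3-(2,6-dimethoxyphenoxy)prop-1-en-2-yl]-2,2-dimethyl-1,3-dioxane | C=C(COc1c(OC)cccc1OC)[C@H]1COC(C)(C)O[C@H]1c1ccc(OCc2ccccc2)c(OC)c1
F2 | step 6 | 4-{2-[(4R,5S)-4-[4-(benzyloxy)-3-methoxyphenyl]-2,2-dimethyl-1,3-dioxan-5-yl]prop-2-en-1-yl}-2,6-dimethoxyphenol | C=C(Cc1cc(OC)c(O)c(OC)c1)[C@H]1COC(C)(C)O[C@H]1c1ccc(OCc2ccccc2)c(OC)c1
F3 | step 7 | spiro-epoxide of 16 at the exocyclic alkene, oxirane oxygen on the face of the C1 aryl group | COc1cc([C@@H]2c3c(cc(OC)c(O)c3OC)C[C@@]4(CO4)[C@H]2CO)ccc1OCc1ccccc1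
F4 | step 7 | (2S,3S,4R)-4-[4-(benzyloxy)-3-methoxyphenyl]-7-hydroxy-3-(hydroxymethyl)-6,8-dimethoxy-1,2,3,4-tetrahydronaphthalene-2-carbaldehyde | COc1cc([C@@H]2c3c(cc(OC)c(O)c3OC)C[C@H](C=O)[C@H]2CO)ccc1OCc1ccccc1
F5 | step 3 | 2-{[2-(chloromethyl)prop-2-en-1-yl]oxy}-1,3-dimethoxybenzene | COc1cccc(OC)c1OCC(=C)CCl
F6 | step 3 | 3-[(2,6-dimethoxyphenoxy)methyl]but-3-enoic acid | COc1cccc(OC)c1OCC(=C)CC(O)=O
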